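The route rests on cutting ring A (cyclohexane C1–C5/C10, ent-kaurane numbering) at C1–C2 and C5–C10, the bond it shares with the ten-membered ring. One radical macrocyclisation–transannulation makes both bonds. It exploits the C9 ketone, which turns C1 into an acceptor and C10 into a radical site, and the quaternary C4, which removes allylic hydrogens and speeds the 6-exo closure. A primary C2 radical closes a 14-membered ring at C1. The C10 radical then attacks C5 and delivers ring A, the ten-membered ring and both stereocentres. The precursor is an all-trans cyclopentanone carrying an iodoalkenyl arm and an isopropenyl ketone arm, its enone masked as a thiophenol adduct.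

Key step: step 13

Remark: ent-kaurane numbers are used throughout (ring A = C1–C5, C10; ring D = C8, C14, C13, C16, C15; C17 on C16; C20 on C10), and "up" is the face of ring D that bears C12.

Step 1
Reactants: 1 (3aR,4S,5R,6aS)-5-hydroxy-4-(hydroxymethyl)hexahydro-2H-cyclopenta[b]furan-2-one
Product: 3 bis-silyl lactone (17-OTBDPS 15-OTES), via mono-TBDPS ether 2 (not isolated)
Conditions: TBDPSCl (1.05 equiv), imidazole, DMF, 0 °C; then TESCl (1.3 equiv), rt
Reagents that add atoms: TBDPSCl, CC(C)(C)[Si](Cl)(c1ccccc1)c1ccccc1; TESCl, CC[Si](Cl)(CC)CC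
Why: Silyl ether formation: the bulky TBDPSCl takes only the primary C17 hydroxyl, and TESCl then caps the secondary C15 hydroxyl with a group that can later be removed alone; no stereocentre is touched, and C13 of the target comes from 1.

Step 2
Reactants: 3 bis-silyl lactone; 4 (2-methylprop-1-en-1-yl)magnesium bromide
Product: 5 C11 isobutenyl ketone with free 14-OH (open form of its hemiketal)
Conditions: THF, −78 °C; aq. NH4Cl
Reagents that add atoms: none
Why: Acylation of a Grignard reagent by a lactone: at −78 °C the magnesium hemiketal alkoxide survives until the quench, so only one alkenyl group adds; C9, C10, C1 and C20 arrive as a latent isopropenyl ketone, and O14 is set free.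

Step 3
Reactants: 5 C11 isobutenyl ketone
Product: 6 14-acetate of the ketone
Conditions: Ac2O, pyridine, cat. DMAP, CH2Cl2, 0 °C to rt
Reagents that add atoms: acetic anhydride, CC(=O)OC(C)=O
Why: Acetylation of the open hydroxy ketone drains the hemiketal equilibrium and turns O14 into the leaving group that step 11 needs.

Step 4
Reactants: 6 14-acetate
Product: 7 (11S)-allylic alcohol
Conditions: (R)-Me-CBS (0.2 equiv), BH3·SMe2, toluene, −40 °C; MeOH, aq. work-up
Reagents that add atoms: none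
Why: CBS reduction: the alkenyl group acts as the large substituent and C12H2 as the small one, so the (R)-oxazaborolidine should give 11S by reagent control, with 1,2-selectivity.

Step 5
Reactants: 7 (11S)-allylic alcohol
Product: 8 (11S)-TBS ether
Conditions: TBSOTf, 2,6-lutidine, CH2Cl2, −78 to 0 °C
Reagents that add atoms: TBSOTf, CC(C)(C)[Si](C)(C)OS(=O)(=O)C(F)(F)F
Why: Silylation with a silyl triflate protects the hindered allylic C11 hydroxyl as a TBS ether that outlasts the TES ether.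

Step 6
Reactants: 8 (11S)-TBS ether
Product: 10 cyclopentanone (C15 ketone; 14-OAc up), via C15 alcohol 9 (not isolated)
Conditions: IBX (3 equiv), wet DMSO, rt
Reagents that add atoms: none
Why: IBX in DMSO is known to cleave TES ethers beside TBS and TBDPS ethers and then oxidises the freed secondary alcohol in the same flask, under neutral conditions that leave the β-acetoxy ketone intact.

Step 7
Reactants: 11 3,3-dimethyldihydrofuran-2(3H)-one
Product: 12 ethyl 4-iodo-2,2-dimethylbutanoate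
Conditions: TMSI, EtOH, CH2Cl2, 0 °C to rt
Reagents that add atoms: iodotrimethylsilane, C[Si](C)(C)I; ethanol, CCO
Why: Silyl iodide opening of a lactone: O-silylation and SN2 attack of iodide at the unhindered OCH2 (C2) give the silyl ester, which ethanol converts into the ethyl ester.

Step 8
Reactants: 12 ethyl 4-iodo-2,2-dimethylbutanoate
Product: 13 4-iodo-2,2-dimethylbutanal
Conditions: DIBAL-H (1.1 equiv), CH2Cl2, −78 °C; Rochelle salt
Reagents that add atoms: none
Why: Partial reduction of a hindered α,α-dimethyl ester: the tetrahedral aluminium acetal is stable at −78 °C and gives the aldehyde (C5) on work-up.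

Step 9
Reactants: 13 4-iodo-2,2-dimethylbutanal
Product: 14 (E)-6-iodo-4,4-dimethylhex-2-enal
Conditions: Ph3P=CHCHO, toluene, 90 °C
Reagents that add atoms: (triphenylphosphoranylidene)acetaldehyde, O=CC=P(c1ccccc1)(c1ccccc1)c1ccccc1
Why: Wittig reaction with a stabilised ylide should give the E-alkene C5=C6, and the neopentyl aldehyde cannot enolise.

Step 10
Reactants: 10 cyclopentanone; 14 (E)-6-iodo-4,4-dimethylhex-2-enal
Product: 15 anti-aldol adduct (7R; C7 down on C8)
Conditions: Bu2BOTf, iPr2NEt, CH2Cl2, −78 °C; then 14; pH 7 buffer, MeOH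
Reagents that add atoms: none
Why: Boron aldol reaction: soft enolisation takes the less hindered C8H2, the aldehyde approaches the lower face opposite to the neighbouring 14-OAc and the C12 arm, and the Zimmerman–Traxler chair of the ring-locked E-enolate gives the anti adduct, which is 7R.

Step 11
Reactants: 15 anti-aldol adduct
Product: 17 thiol adduct (14-SPh down; C7 up; 7R-OH), via hydroxy enone 16 (not isolated)
Conditions: DBU (1.1 equiv), CH2Cl2, −20 °C; then PhSH (1.05 equiv), 0 °C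
Reagents that add atoms: thiophenol, Sc1ccccc1
Why: E1cB loss of acetate (hydroxide at C7 is a far poorer leaving group) followed by thia-Michael addition: the thiolate adds to C14 anti to the C12 arm, reversible protonation puts C7 trans to sulfur and so cis to C12, the small amount of free base keeps SN2 at the iodide slow, and C7 is untouched.

Step 12
Reactants: 17 thiol adduct
Product: 20 cascade precursor (isopropenyl ketone; 7R-OAc; 14-SPh; primary iodide), via C7 acetate 18 (not isolated), via C9 hydroperoxide 19 (not isolated)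
Conditions: Ac2O, pyridine, cat. DMAP, CH2Cl2, 0 °C, dark; then O2, TPP, visible light, −10 °C
Reagents that add atoms: acetic anhydride, CC(=O)OC(C)=O; oxygen, O=O
Why: Acetylation, then Schenck ene reaction and Kornblum–DeLaMare-type dehydration in one flask: allylic 1,3-strain holds C11–H in the alkene plane, so singlet oxygen abstracts a methyl hydrogen and bonds to C9, the peracetate collapses to the C9 ketone, the aryl sulfide mainly quenches singlet oxygen physically in an aprotic solvent, and the 1,2-disubstituted C5=C6 is inert.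

Step 13
Reactants: 20 cascade precursor
Product: 21 tricyclic sulfide (5R 10R; ring A plus ten-membered ring)
Conditions: (TMS)3SiH (1.3 equiv), AIBN (0.3 equiv), syringe pump over 12 h into benzene at 80 °C, final 1 mM
Reagents that add atoms: none
Why: The silyl radical abstracts iodine from 20, the nucleophilic primary C2 radical adds to the unhindered CH2 terminus C1 of the isopropenyl ketone, the tertiary C10 radical next to the C9 ketone then adds across the ring to C5 of the E-alkene, and the secondary C6 radical takes hydrogen from the silane. The closest known reaction type is the cascade radical macrocyclisation–transannulation of ω-iodoalkyl enones under tin or silicon hydride at high dilution. The first closure is 14-endo-trig, and the second is 6-exo-trig and divides the 14-membered ring into cyclohexane ring A and the ten-membered ring. C5 is set by C7: with C7–H eclipsing the alkene (allylic 1,3-strain) the acetate points to the periphery, and C10 can reach only the inner face, the one that carries C8, which gives 5R. C10 is set by the chair-like transition state in which C6 and the C9 acyl chain, both members of the ten-membered ring, are pseudo-equatorial and C20 is axial, which gives the trans 5R,10R pair. The C10 radical must find no other acceptor and must outrun reduction: the cyclopentenone is masked so that C5=C6 is the only alkene left, the all-trans ring D holds both arms on one face, the quaternary C4 offers no allylic hydrogen for a 1,5-shift and accelerates closure, and slow addition of the slow donor (TMS)3SiH holds back early hydrogen transfer.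

Step 14
Reactants: 21 tricyclic sulfide
Product: 23 bridged cyclopentenone (C8=C14), via sulfoxide 22 (not isolated)
Conditions: mCPBA (1.0 equiv), CH2Cl2, −78 °C; then CaCO3, toluene, 50 °C
Reagents that add atoms: mCPBA, O=C(OO)c1cccc(Cl)c1 (its oxygen stands in 22 and leaves again with the sulfur)
Why: Sulfide oxidation and thermal syn-elimination of a β-keto sulfoxide: the acidic H8 lies cis to sulfur, so C8=C14 forms under neutral conditions in which no C8 enolate can expel the C7 acetate.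

Step 15
Reactants: 23 bridged cyclopentenone
Product: 24 11,17-diol
Conditions: HF·pyridine, pyridine, THF, 0 °C to rt
Reagents that add atoms: none
Why: Fluoride-mediated desilylation under buffered conditions removes the TBS and TBDPS ethers without touching the allylic acetate or the enone.

Step 16
Reactants: 24 11,17-diol
Product: 26 CNP0159088.1 (target), via C17 mesylate 25 (not isolated)
Conditions: MsCl (1.1 equiv), Et3N (4 equiv), CH2Cl2, −30 to 0 °C
Reagents that add atoms: methanesulfonyl chloride, CS(=O)(=O)Cl (stands in 25 only)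
Why: Selective mesylation of the primary C17 hydroxyl over the hindered, hydrogen-bonded C11 hydroxyl, then E1cB elimination through the C16 enolate, gives the exocyclic methylene; C8 no longer bears a hydrogen, so the C7 acetate is safe.

Compound list
1 | (3aR,4S,5R,6aS)-5-hydroxy-4-(hydroxymethyl)hexahydro-2H-cyclopenta[b]furan-2-one; supplies C8 and C11–C17; C12, O14, O15 up, C17 down | O=C1C[C@@H]2[C@@H](CO)[C@H](O)C[C@@H]2O1 | starting material
2 | 17-O-TBDPS ether of 1 | O=C1C[C@@H]2[C@@H](CO[Si](c3ccccc3)(c3ccccc3)C(C)(C)C)[C@H](O)C[C@@H]2O1 | intermediate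
3 | 17-O-TBDPS 15-O-TES lactone | O=C1C[C@@H]2[C@@H](CO[Si](c3ccccc3)(c3ccccc3)C(C)(C)C)[C@H](O[Si](CC)(CC)CC)C[C@@H]2O1 | intermediate
4 | (2-methylprop-1-en-1-yl)magnesium bromide | CC(C)=C[Mg]Br | starting material
5 | C11 isobutenyl ketone; 14-OH up and free | CC(C)=CC(=O)C[C@@H]1[C@@H](CO[Si](c2ccccc2)(c2ccccc2)C(C)(C)C)[C@H](O[Si](CC)(CC)CC)C[C@@H]1O | intermediate
6 | 14-acetate of 5 | CC(C)=CC(=O)C[C@@H]1[C@@H](CO[Si](c2ccccc2)(c2ccccc2)C(C)(C)C)[C@H](O[Si](CC)(CC)CC)C[C@@H]1OC(C)=O | intermediate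
7 | (11S)-allylic alcohol | CC(C)=C[C@@H](O)C[C@@H]1[C@@H](CO[Si](c2ccccc2)(c2ccccc2)C(C)(C)C)[C@H](O[Si](CC)(CC)CC)C[C@@H]1OC(C)=O | intermediate
8 | (11S)-TBS ether | CC(C)=C[C@@H](O[Si](C)(C)C(C)(C)C)C[C@@H]1[C@@H](CO[Si](c2ccccc2)(c2ccccc2)C(C)(C)C)[C@H](O[Si](CC)(CC)CC)C[C@@H]1OC(C)=O | intermediate
9 | C15 alcohol (TES removed) | CC(C)=C[C@@H](O[Si](C)(C)C(C)(C)C)C[C@@H]1[C@@H](CO[Si](c2ccccc2)(c2ccccc2)C(C)(C)C)[C@H](O)C[C@@H]1OC(C)=O | intermediate
10 | C15 ketone; 14-OAc and C12 up, C17 down | CC(C)=C[C@@H](O[Si](C)(C)C(C)(C)C)C[C@@H]1[C@@H](CO[Si](c2ccccc2)(c2ccccc2)C(C)(C)C)C(=O)C[C@@H]1OC(C)=O | intermediate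
11 | 3,3-dimethyldihydrofuran-2(3H)-one; supplies C2–C5 and both C4 methyl groups | CC1(C)CCOC1=O | starting material
12 | ethyl 4-iodo-2,2-dimethylbutanoate | CCOC(=O)C(C)(C)CCI | intermediate
13 | 4-iodo-2,2-dimethylbutanal | O=CC(C)(C)CCI | intermediate
14 | (E)-6-iodo-4,4-dimethylhex-2-enal (C2–C7) | O=C/C=C/C(C)(C)CCI | intermediate
15 | anti-aldol adduct; 7R; C7 down and H8 up on C8; 14-OAc up | CC(C)=C[C@@H](O[Si](C)(C)C(C)(C)C)C[C@@H]1[C@@H](CO[Si](c2ccccc2)(c2ccccc2)C(C)(C)C)C(=O)[C@@H]([C@H](O)/C=C/C(C)(C)CCI)[C@@H]1OC(C)=O | intermediate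
16 | 2-(1-hydroxyalkenyl)cyclopent-2-enone; 7R; C8=C14 | CC(C)=C[C@@H](O[Si](C)(C)C(C)(C)C)C[C@@H]1[C@@H](CO[Si](c2ccccc2)(c2ccccc2)C(C)(C)C)C(=O)C([C@H](O)/C=C/C(C)(C)CCI)=C1 | intermediate
17 | thiol adduct; 14-SPh down, C7 up, C12 up, C17 down; 7R-OH | CC(C)=C[C@@H](O[Si](C)(C)C(C)(C)C)C[C@@H]1[C@@H](CO[Si](c2ccccc2)(c2ccccc2)C(C)(C)C)C(=O)[C@H]([C@H](O)/C=C/C(C)(C)CCI)[C@H]1Sc1ccccc1 | intermediate
18 | C7 acetate of 17 | CC(C)=C[C@@H](O[Si](C)(C)C(C)(C)C)C[C@@H]1[C@@H](CO[Si](c2ccccc2)(c2ccccc2)C(C)(C)C)C(=O)[C@H]([C@H](OC(C)=O)/C=C/C(C)(C)CCI)[C@H]1Sc1ccccc1 | intermediate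
19 | C9 allylic hydroperoxide (C9 epimers; C10=C1 formed) | C=C(C)C(OO)[C@@H](O[Si](C)(C)C(C)(C)C)C[C@@H]1[C@@H](CO[Si](c2ccccc2)(c2ccccc2)C(C)(C)C)C(=O)[C@H]([C@H](OC(C)=O)/C=C/C(C)(C)CCI)[C@H]1Sc1ccccc1 | intermediate
20 | cascade precursor; C9 isopropenyl ketone, 11S-OTBS, 7R-OAc, E-C5=C6, C2 iodide | C=C(C)C(=O)[C@@H](O[Si](C)(C)C(C)(C)C)C[C@@H]1[C@@H](CO[Si](c2ccccc2)(c2ccccc2)C(C)(C)C)C(=O)[C@H]([C@H](OC(C)=O)/C=C/C(C)(C)CCI)[C@H]1Sc1ccccc1 | intermediate
21 | tricyclic sulfide; 5R,7R,10R,11S,13R; 14-SPh down, H8 down | CC(C)(C)[Si](c1ccccc1)(c1ccccc1)OC[C@H]1C(=O)[C@H]2[C@@H](Sc3ccccc3)[C@@H]1C[C@H](O[Si](C)(C)C(C)(C)C)C(=O)[C@]1(C)CCCC(C)(C)[C@H]1C[C@H]2OC(C)=O | intermediate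
22 | sulfoxide of 21 (epimers at sulfur) | CC(C)(C)[Si](c1ccccc1)(c1ccccc1)OC[C@H]1C(=O)[C@H]2[C@@H](S(=O)c3ccccc3)[C@@H]1C[C@H](O[Si](C)(C)C(C)(C)C)C(=O)[C@]1(C)CCCC(C)(C)[C@H]1C[C@H]2OC(C)=O | intermediate
23 | bridged cyclopentenone; C8=C14; 17-OTBDPS, 11-OTBS | CC(C)(C)[Si](c1ccccc1)(c1ccccc1)OC[C@H]1C(=O)C2=C[C@@H]1C[C@H](O[Si](C)(C)C(C)(C)C)C(=O)[C@]1(C)CCCC(C)(C)[C@H]1C[C@H]2OC(C)=O | intermediate
24 | 11,17-diol | OC[C@H]1C(=O)C2=C[C@@H]1C[C@H](O)C(=O)[C@]1(C)CCCC(C)(C)[C@H]1C[C@H]2OC(C)=O | intermediate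
25 | C17 mesylate | CS(=O)(=O)OC[C@H]1C(=O)C2=C[C@@H]1C[C@H](O)C(=O)[C@]1(C)CCCC(C)(C)[C@H]1C[C@H]2OC(C)=O | intermediate
26 | CNP0159088.1; 5R,7R,10R,11S,13S | C=C1C(=O)C2=C[C@@H]1C[C@H](O)C(=O)[C@]1(C)CCCC(C)(C)[C@H]1C[C@H]2OC(C)=O | target

Total step count: 16. Longest linear sequence: 13 (steps 1–6 and 10–16).

Steps most likely to fail

Step 13. Early hydrogen transfer to the C2 or C10 radical, 7-endo attack at C6, or poor facial selectivity at C5 may spoil the cascade. The fallback separates the two ring closures. It sets out from 8 and comes back at 23.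
- The conditions of step 12 turn 8 into the isopropenyl ketone F1.
- (TMS)3SiH/AIBN with an excess of 14 joins C2 to C1 and closes C10 onto C5 of the enal, now an activated acceptor. This gives the ring-A aldehyde F2.
- IBX gives the C15 ketone F3, and DBU removes acetic acid to give the cyclopentenone F4.
- I2/pyridine gives the α-iodo enone F5.
- A Nozaki–Hiyama–Kishi closure (CrCl2, cat. NiCl2, DMSO/THF, high dilution) joins C7 to C8 and gives the macrocyclic allylic alcohol F6.
- Ac2O/pyridine leads to 23.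

Step 10. β-Elimination of the C14 acetate from the boron enolate before the aldehyde arrives, or enolisation towards C16, may consume the ketone. The fallback avoids the enolate. It sets out from 10 and comes back at 16.
- DBU gives the cyclopentenone F7.
- I2/pyridine gives the α-iodo enone F8.
- An intermolecular Nozaki–Hiyama–Kishi coupling with 14 under a chiral sulfonamide ligand on chromium sets 7R by reagent control and gives 16.

Step 12. Oxidation of the sulfide by singlet oxygen with early loss of the mask, or base-induced loss of the C7 acetate, may occur. The fallback moves the ene reaction in front of the sulfur chemistry and carries C9 at the alcohol level. It sets out from 10 and comes back at 20.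
- O2/TPP/light followed by PPh3 gives the C9 allylic alcohol F9, and TESCl/imidazole gives the TES ether F10.
- The conditions of step 10 give the aldol adduct F11, and those of step 11 give the thiol adduct F12.
- Ac2O/pyridine gives the C7 acetate F13.
- PPTS/MeOH frees the C9 alcohol F14.
- Dess–Martin periodinane, which tolerates the sulfide, gives 20.

Further compounds
F1 | step 13 | isopropenyl ketone (15-OTES; 14-OAc) | C=C(C)C(=O)[C@@H](O[Si](C)(C)C(C)(C)C)C[C@@H]1[C@@H](CO[Si](c2ccccc2)(c2ccccc2)C(C)(C)C)[C@H](O[Si](CC)(CC)CC)C[C@@H]1OC(C)=O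
F2 | step 13 | ring-A aldehyde (5R,10R) | CC(=O)O[C@H]1C[C@@H](O[Si](CC)(CC)CC)[C@H](CO[Si](c2ccccc2)(c2ccccc2)C(C)(C)C)[C@H]1C[C@H](O[Si](C)(C)C(C)(C)C)C(=O)[C@]1(C)CCCC(C)(C)[C@H]1CC=O
F3 | step 13 | C15 ketone aldehyde | CC(=O)O[C@H]1CC(=O)[C@H](CO[Si](c2ccccc2)(c2ccccc2)C(C)(C)C)[C@H]1C[C@H](O[Si](C)(C)C(C)(C)C)C(=O)[C@]1(C)CCCC(C)(C)[C@H]1CC=O
F4 | step 13 | cyclopentenone aldehyde | CC(C)(C)[Si](c1ccccc1)(c1ccccc1)OC[C@H]1C(=O)C=C[C@@H]1C[C@H](O[Si](C)(C)C(C)(C)C)C(=O)[C@]1(C)CCCC(C)(C)[C@H]1CC=O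
F5 | step 13 | α-iodo enone aldehyde | CC(C)(C)[Si](c1ccccc1)(c1ccccc1)OC[C@H]1C(=O)C(I)=C[C@@H]1C[C@H](O[Si](C)(C)C(C)(C)C)C(=O)[C@]1(C)CCCC(C)(C)[C@H]1CC=O
F6 | step 13 | macrocyclic (7R)-allylic alcohol | CC(C)(C)[Si](c1ccccc1)(c1ccccc1)OC[C@H]1C(=O)C2=C[C@@H]1C[C@H](O[Si](C)(C)C(C)(C)C)C(=O)[C@]1(C)CCCC(C)(C)[C@H]1C[C@H]2O
F7 | step 10 | cyclopentenone with isobutenyl arm | CC(C)=C[C@@H](O[Si](C)(C)C(C)(C)C)C[C@@H]1[C@@H](CO[Si](c2ccccc2)(c2ccccc2)C(C)(C)C)C(=O)C=C1
F8 | step 10 | α-iodo enone with isobutenyl arm | CC(C)=C[C@@H](O[Si](C)(C)C(C)(C)C)C[C@@H]1[C@@H](CO[Si](c2ccccc2)(c2ccccc2)C(C)(C)C)C(=O)C(I)=C1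
F9 | step 12 | C9 allylic alcohol of the C15 ketone | C=C(C)C(O)[C@@H](O[Si](C)(C)C(C)(C)C)C[C@@H]1[C@@H](CO[Si](c2ccccc2)(c2ccccc2)C(C)(C)C)C(=O)C[C@@H]1OC(C)=O
F10 | step 12 | C9 TES ether | C=C(C)C(O[Si](CC)(CC)CC)[C@@H](O[Si](C)(C)C(C)(C)C)C[C@@H]1[C@@H](CO[Si](c2ccccc2)(c2ccccc2)C(C)(C)C)C(=O)C[C@@H]1OC(C)=O
F11 | step 12 | anti-aldol adduct (7R) of F10 | C=C(C)C(O[Si](CC)(CC)CC)[C@@H](O[Si](C)(C)C(C)(C)C)C[C@@H]1[C@@H](CO[Si](c2ccccc2)(c2ccccc2)C(C)(C)C)C(=O)[C@@H]([C@H](O)/C=C/C(C)(C)CCI)[C@@H]1OC(C)=O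
F12 | step 12 | thiol adduct (14-SPh down; C7 up) | C=C(C)C(O[Si](CC)(CC)CC)[C@@H](O[Si](C)(C)C(C)(C)C)C[C@@H]1[C@@H](CO[Si](c2ccccc2)(c2ccccc2)C(C)(C)C)C(=O)[C@H]([C@H](O)/C=C/C(C)(C)CCI)[C@H]1Sc1ccccc1
F13 | step 12 | C7 acetate of F12 | C=C(C)C(O[Si](CC)(CC)CC)[C@@H](O[Si](C)(C)C(C)(C)C)C[C@@H]1[C@@H](CO[Si](c2ccccc2)(c2ccccc2)C(C)(C)C)C(=O)[C@H]([C@H](OC(C)=O)/C=C/C(C)(C)CCI)[C@H]1Sc1ccccc1
F14 | step 12 | free C9 allylic alcohol | C=C(C)C(O)[C@@H](O[Si](C)(C)C(C)(C)C)C[C@@H]1[C@@H](CO[Si](c2ccccc2)(c2ccccc2)C(C)(C)C)C(=O)[C@H]([C@H](OC(C)=O)/C=C/C(C)(C)CCI)[C@H]1Sc1ccccc1
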